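The pitfall in a catalysed flask is to let the starting material decay exponentially, with a rate constant proportional to the catalyst, and so to expect a row of yields that bends over as the charge grows.

all flasks: starting material 0.40 M

| charge | free catalyst | remark | time |
|---|---|---|---|
| elm | 7.3 mM | run made earlier |  |
| alder | 40 mM | run made earlier |  |
| spring | 6.0 mM |  | 2.5 min |
| dusk | 10 mM |  | 2.5 min |
| midnight | 15 mM |  | 2.5 min |
| dawn | 25 mM |  | 2.5 min |
| summer | 30 mM |  | 2.5 min |

| run | time / min | target / % | starting material / % |
|---|---|---|---|
| elm | 0.167 | 0 | 96 |
| elm | 0.500 | 0 | 100 |
| elm | 0.833 | 5 | 93 |
| elm | 1.33 | 3 | 92 |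
| elm | 2.00 | 4 | 89 |
| elm | 2.50 | 8 | 88 |
| alder | 0.200 | 4 | 88 |
| alder | 0.333 | 9 | 85 |
| alder | 0.500 | 8 | 81 |
| alder | 0.833 | 18 | 73 |
| alder | 1.50 | 36 | 56 |
| alder | 2.50 | 53 | 33 |

(readings scatter by 2 percentage points)

- the analysis behind the earlier runs scatters by 2 percentage points, standard deviation
- a reading or a percentage of target counts all its forms, free or not
- "hardly changes" means that all values lie within two and a half points (for a concentration: within two and a half percent of the largest)

1. amount of target at the end, in percent of the starting material charged for spring, dusk, midnight, dawn, summer, in this order
2. the shape of the row from first to last (hardly changes / rises, then falls / falls all the way / rises all the way / falls, then rises)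

Two chemists dispute this row. The first holds that view, the bend, and scales alder's 53% of target at 2.50 min through an exponential. That gives 10.7% for spring and 43.2% for summer, a ratio of 4.04, below the charge ratio of 5.00.

The second holds that the catalyst works at a steady pace whatever the starting material does, and the forecast is this side's number: 5%, 11%, 18%, 31%, 38%, so that the row rises all the way. Its ground: “Target then grows linearly with time, which is zero order in starting material”. With its small offset for lost catalyst, its ratio is 7.60.

My own reckoning takes the straight line without the offset. Alder's target slope from 0.833 min to 2.50 min gives 2.10 min⁻¹, the turnover rate, meaning moles of target made per mole of catalyst charged per minute. It gives 7.87% for spring, somewhat above the forecast.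

Held against elm, the bend gives 12.9% and the turnover rate 9.58%. Elm read 8% at 2.50 min, with a scatter of 2 percentage points, so the bend lies further from that reading than the line.

The simulation gives 7.60%, 13.8%, 21.4%, 35.7% and 42.4%, and the row rises all the way.

    starting material + free catalyst ⇌ catalyst intermediate A (K = 4.30 L mol⁻¹, k = 0.870 L mol⁻¹ s⁻¹)
    catalyst intermediate A ⇌ catalyst intermediate B (K = 86.0, k = 0.360 s⁻¹)
    catalyst intermediate B → free catalyst + target (k = 0.0780 s⁻¹)
    target → over-reaction product (k = 0.00960 s⁻¹)
    crystals ⇌ target, rate k5*(cs5 - [target]) while solid is left; crystals form when [target] > cs5 (solubility = 7.80 mM, k = 0.100 s⁻¹)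

The ratio of last to first is 5.58, above both the charge ratio of 5.00 and the bend's 4.04, so it matches neither view. The turnover rate is nearer at spring, 7.87% against the simulated 7.60%, but the bend is nearer at summer, 43.2% against the simulated 42.4%. The bend's region is summer's charge and the late flask, and a forecast of this kind goes wrong in the late flask: spring at 25.0 min holds 53.0% target, where the turnover rate gives 78.7%, with 13.9% starting material left. In spring at 1.15 min, the half-life of starting material by the forward binding step alone is 9.4 min, longer than the run's 2.5 min. At spring's end 88% of the starting material is left, and catalyst intermediate B, the resting state, holds 61.3% of the catalyst charged.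

The earlier runs and the new flask stem from a simulated flask with constants of no real substance, noise included.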